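**Assumptions:** 6-Bromohexan-2-one is commercially available. PhMgBr and allylMgBr count as starting materials of 8 and 5 non-H atoms. The BINOL catalyst enantiomer is the one that gives the (S)-carbinol, to be matched empirically.

**Retrosynthetic overview**
1. The cis-fused furo[3,2-b]furanone forms in one operation. A SmI2 ketyl radical (C6a) does a 5-exo addition to the β-carbon of a β-alkoxyacrylate, closing the tetrahydrofuran ring (C3a–C6a bond). The Sm(III) alkoxide then lactonizes onto the ester.
2. The β-alkoxyacrylate comes from oxa-Michael addition of a tertiary β-hydroxy methyl ketone to ethyl propiolate.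
3. The β-hydroxy ketone comes from Wacker oxidation of a homoallylic tertiary alcohol. That alcohol comes from enantioselective allylation of 12-phenyldodecan-2-one, which sets C5 (the tertiary ether carbon).
4. The ketone comes from a Negishi coupling of Ph(CH2)6ZnBr with 6-bromohexan-2-one. The bromide comes from PhMgBr and 1,6-dibromohexane.

**Route**

**Step 1**
Reactants: 1 (phenylmagnesium bromide), 2 (1,6-dibromohexane, 3 equiv)
Product: 3 (6-bromohexyl)benzene
Conditions: Li2CuCl4 (3 mol %), THF, 0 °C → rt
Reagents that add atoms: none
Why: Cu-catalysed Kumada–Kochi coupling of an aryl Grignard with a primary alkyl bromide, and the excess dibromide suppresses double arylation.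

**Step 2**
Reactants: 3, 4 (6-bromohexan-2-one)
Product: 5 (12-phenyldodecan-2-one)
Conditions: (i) Zn dust, LiCl, BrCH2CH2Br/TMSCl (cat.), THF, 50 °C; (ii) 4, Pd2(dba)3 (2 mol %), PCyp2Ph (8 mol %), N-methylimidazole, THF/NMP, rt
Reagents that add atoms: none
Why: The alkylzinc bromide forms in situ, and a Negishi alkyl–alkyl coupling of primary bromides (Fu-type Pd/phosphine) tolerates the ketone.

**Step 3**
Reactants: 5, 6 (allylmagnesium bromide, used as allyl-B(OiPr)2 prepared in situ with B(OiPr)3)
Product: 7 (S)-4-methyl-14-phenyltetradec-1-en-4-ol
Conditions: allyl-B(OiPr)2 (1.5 equiv), 3,3′-Br2-BINOL (15 mol %; the enantiomer that gives the (S)-carbinol), iPrOH (2 equiv), PhMe, 40 °C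
Reagents that add atoms: allyldiisopropoxyborane, C=CCB(OC(C)C)OC(C)C
Why: BINOL-catalysed asymmetric allylboration of a methyl ketone, with the chiral borate transferring allyl to one ketone face, sets the tertiary carbinol C5 as (S) and this centre is never touched again.

**Step 4**
Reactants: 7
Product: 8 (S)-4-hydroxy-4-methyl-14-phenyltetradecan-2-one
Conditions: PdCl2 (10 mol %), CuCl (1 equiv), O2 (1 atm), DMF/H2O 7:1, rt
Reagents that add atoms: water (O); dioxygen (O=O) as terminal oxidant
Why: Tsuji–Wacker oxidation is Markovnikov-selective for the terminal alkene and the tertiary stereocentre is not involved.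

**Step 5**
Reactants: 8, 9 (ethyl propiolate)
Product: 10 ethyl (2E)-3-{[(4S)-4-methyl-2-oxo-14-phenyltetradecan-4-yl]oxy}prop-2-enoate
Conditions: PMe3 (10 mol %), CH2Cl2, 0 °C → rt
Reagents that add atoms: none
Why: Phosphine-catalysed oxa-Michael addition of the tertiary alcohol to the propiolate gives the thermodynamically favoured (E)-β-alkoxyacrylate; no new stereocentre forms.

**Step 6**
Reactants: 10
Product: 11 target, (3aR,5S,6aR)-5,6a-dimethyl-5-(10-phenyldecyl)tetrahydrofuro[3,2-b]furan-2(3H)-one
Conditions: SmI2 (3.2 equiv), HMPA (8 equiv), t-BuOH (2 equiv), THF, –78 → 0 °C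
Reagents that add atoms: none (EtOH is lost)
Why: SmI2 ketyl–olefin reductive cyclization (Nakata-type) forms the ketyl at C6a, adds it 5-exo to the β-carbon of the acrylate, and the resulting α-ester radical is reduced and protonated. The Sm(III) alkoxide then lactonizes. Sm(III) chelation of the ketyl oxygen and the ester C=O should place O–Sm cis to the CH2CO2Et arm, and only that cis isomer can lactonize, which fixes the cis ring fusion with Me(C6a) trans to the arm. The pseudo-equatorial preference of the long chain at C5 (a 1,3-cis Beckwith preference) should put the chain endo, as in the target. That preference is weak because Me and the chain are similar in size, so the diastereomer ratio is expected to be modest (about 2:1), and the desired isomer is separated by chromatography.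

**Compound list**
1 | phenylmagnesium bromide | Br[Mg]c1ccccc1 | starting material
2 | 1,6-dibromohexane | BrCCCCCCBr | starting material
3 | (6-bromohexyl)benzene | BrCCCCCCc1ccccc1 | intermediate
4 | 6-bromohexan-2-one | CC(=O)CCCCBr | starting material
5 | 12-phenyldodecan-2-one | CC(=O)CCCCCCCCCCc1ccccc1 | intermediate
6 | allylmagnesium bromide | C=CC[Mg]Br | starting material
7 | (S)-4-methyl-14-phenyltetradec-1-en-4-ol | C=CC[C@@](C)(O)CCCCCCCCCCc1ccccc1 | intermediate
8 | (S)-4-hydroxy-4-methyl-14-phenyltetradecan-2-one | CC(=O)C[C@@](C)(O)CCCCCCCCCCc1ccccc1 | intermediate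
9 | ethyl propiolate | C#CC(=O)OCC | starting material
10 | ethyl (2E)-3-{[(4S)-4-methyl-2-oxo-14-phenyltetradecan-4-yl]oxy}prop-2-enoate | CCOC(=O)/C=C/O[C@](C)(CC(C)=O)CCCCCCCCCCc1ccccc1 | intermediate
11 | plakortolide ether, (3aR,5S,6aR)-5,6a-dimethyl-5-(10-phenyldecyl)tetrahydrofuro[3,2-b]furan-2(3H)-one | C[C@]1(CCCCCCCCCCc2ccccc2)C[C@@]2(C)OC(=O)C[C@H]2O1 | target

**Totals:** 6 steps in total. The longest linear sequence is 6 steps (1 → 2 → 3 → 4 → 5 → 6).

**Three steps most likely to fail**
1. **Step 6 (SmI2 cyclization/lactonization):**
   - Risks: the diastereomer ratio at C5 relative to C6a/C3a may be poor. The Sm(III)-enolate could also undergo β-alkoxide elimination, opening the new ether ring, or the trans-hydroxy ester could form and fail to lactonize.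
   - Fallback: Ti(III) ketyl cyclization (Cp2TiCl2, Zn, collidine·HCl), or a photoredox ketyl–acrylate cyclization with a Lewis acid. Both use a different metal–oxygen chelate and rely on the Ti–O or Lewis-acid-bound ketyl geometry to control the cis-lactone pathway.
2. **Step 3 (enantioselective allylation of an aliphatic methyl ketone):**
   - Risk: ee may be below 90 % for a dialkyl ketone with a remote phenyl group.
   - Fallback: make racemic 7 with allylMgBr and resolve it by preparative chiral SFC/HPLC.
3. **Step 5 (tertiary alcohol + propiolate on a β-hydroxy ketone):**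
   - Risk: base could trigger retro-aldol or dehydration of 8.
   - Fallback: add the alcohol of 7 to ethyl propiolate first, when there is no β-carbonyl, and then run the Wacker oxidation on the acrylate-bearing alkene. This reverses the order of steps 4 and 5.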